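**Plan**
1. Retrosynthesis: the aryl O–S bond is cut last (sulfation of the only free phenol). A helper hydroxyl is placed on C2, and the decalin is then cut at C2–C3 (carbonyl-ene) and at the ring-fusion bond C5–C10 (ene) to give the acyclic dienal 21. Compound 21 is cut at C10=C1 (Wittig), C6–C7 (allylic coupling) and the two exocyclic C9–C bonds (lactone alkylations).
2. Enabling feature: in ring A the exocyclic C4=C11 methylene sits on the carbon next to the quaternary ring-fusion carbon C5, whose neighbour C10 bears H and the C1 methylene. The array C11=C4–C5–C10–C1–H is the product pattern of an ene reaction between a C5=C4(CH3)2 alkene and a C10=C1 enal. With OH on C2, the array C11=C4–C3–C2–OH is the product pattern of a carbonyl-ene reaction.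
3. Forward: arene fragment 8 and lactone 9 are joined at C9, then the C6–C4 chain and the enal are attached. Ring B closes first (C5–C10) and ring A second (C2–C3) in the same flask. C2 is then deoxygenated, the phenol freed, sulfated, and the silyl groups removed.
4. Stereochemistry: C8 comes from (R)-lactone 9. C9 is set by enolate alkylation anti to the C8 methyl. C5 and C10 are set in the chair transition state of the ene ring closure, steered by C8 and C9.
5. Conventions: locants C1–C11 follow the rearranged-drimane (avarane) numbering: ring A = C1–C5 and C10, ring B = C5–C10, C11 = exocyclic CH2 on C4. Ar* = 2-(methoxymethoxy)-3-[(triisopropylsilyl)oxy]-5-{[(triisopropylsilyl)oxy]methyl}phenyl.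

Key step: step 13

Remark: the target is drawn as the free aryl hydrogen sulfate, so it is assumed to be handled as a salt and released as the acid by cation exchange only at the end; (R)-4-methyloxolan-2-one and 1-bromo-2,3-dimethylbut-2-ene are taken as catalogue compounds.

**Route**

Step 1
Reactants: 1 3,4-dihydroxybenzaldehyde
Product: 2 3-hydroxy-4-(methoxymethoxy)benzaldehyde
Conditions: MOMCl (1.05 equiv), K2CO3, acetone, 0 °C to rt
Reagents that add atoms: chloromethyl methyl ether, COCCl
Why: Williamson-type O-alkylation of the monophenoxide should occur at the more acidic 4-OH, which is para to the formyl group.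

Step 2
Reactants: 2 3-hydroxy-4-(methoxymethoxy)benzaldehyde
Product: 3 5-(hydroxymethyl)-2-(methoxymethoxy)phenol
Conditions: NaBH4, MeOH, 0 °C
Reagents that add atoms: none
Why: Borohydride reduction of the aldehyde, to which the methoxymethyl ether is inert.

Step 3
Reactants: 3 5-(hydroxymethyl)-2-(methoxymethoxy)phenol
Product: 4 triisopropyl{[4-(methoxymethoxy)-3-(triisopropylsilyloxy)phenyl]methoxy}silane
Conditions: i-Pr3SiCl (2.4 equiv), imidazole, DMF, rt
Reagents that add atoms: chlorotriisopropylsilane, CC(C)[Si](Cl)(C(C)C)C(C)C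
Why: Imidazole-promoted silylation of the phenol and the primary alcohol gives two bulky silyl ethers that resist bases, hydrides and organometallics and that fluoride removes together at the end.

Step 4
Reactants: 4 triisopropyl{[4-(methoxymethoxy)-3-(triisopropylsilyloxy)phenyl]methoxy}silane
Product: 7 Ar*CH2OH, {2-(methoxymethoxy)-3-(triisopropylsilyloxy)-5-[(triisopropylsilyloxy)methyl]phenyl}methanol, via aryllithium 5 (not isolated), via aldehyde 6 (not isolated)
Conditions: n-BuLi, TMEDA, THF, −78 to 0 °C; DMF, −78 °C; then MeOH, NaBH4, 0 °C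
Reagents that add atoms: N,N-dimethylformamide, CN(C)C=O
Why: Directed ortho-metalation, in which the methoxymethoxy group directs lithiation to its only free ortho position, followed by formylation with DMF and borohydride reduction in the same flask.

Step 5
Reactants: 7 Ar*CH2OH
Product: 8 Ar*CH2Br, 1-(bromomethyl)-2-(methoxymethoxy)-3-(triisopropylsilyloxy)-5-[(triisopropylsilyloxy)methyl]benzene
Conditions: CBr4, PPh3, 2,6-lutidine, CH2Cl2, 0 °C
Reagents that add atoms: tetrabromomethane, BrC(Br)(Br)Br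
Why: Appel bromination of the benzylic alcohol under buffered, acid-free conditions that spare the methoxymethyl and silyl ethers.

Step 6
Reactants: 9 (R)-4-methyloxolan-2-one
Product: 11 (3R,4R)-3,4-dimethyloxolan-2-one (trans), via lithium enolate 10 (not isolated)
Conditions: LiN(i-Pr)2, THF, −78 °C; MeI, −78 to −40 °C
Reagents that add atoms: iodomethane, CI
Why: Kinetic lithium enolate alkylation of the γ-lactone, in which the methyl should enter trans to the C8 methyl, although this C9 centre is flattened again in step 7.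

Step 7
Reactants: 11 (3R,4R)-3,4-dimethyloxolan-2-one; 8 Ar*CH2Br
Product: 13 (3R,4R)-3-(Ar*CH2)-3,4-dimethyloxolan-2-one, via lithium enolate 12 (not isolated)
Conditions: LiN(i-Pr)2, THF, −78 °C; 8, DMPU, −78 to −30 °C
Reagents that add atoms: none
Why: Enolate alkylation of a β-substituted γ-butyrolactone, in which the benzylic bromide approaches the planar enolate anti to the C8 methyl and so sets the quaternary C9 with the arylmethyl group trans and the C9 methyl cis to the C8 methyl.

Step 8
Reactants: 13 (3R,4R)-3-(Ar*CH2)-3,4-dimethyloxolan-2-one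
Product: 14 (3R,4R)-3-(Ar*CH2)-3,4-dimethyloxolan-2-ol (lactol, both C2 epimers)
Conditions: i-Bu2AlH (1.2 equiv), CH2Cl2, −78 °C; aq. KNaC4H4O6
Reagents that add atoms: none
Why: Partial reduction of the lactone stops at the lactol because the tetrahedral aluminium acetal is stable at −78 °C, and C8 and C9 are untouched.

Step 9
Reactants: 14 lactol; 15 (1,3-dioxolan-2-ylmethyl)triphenylphosphonium bromide
Product: 16 (2R,3S,4Z)-3-(Ar*CH2)-5-(1,3-dioxolan-2-yl)-2,3-dimethylpent-4-en-1-ol
Conditions: 15 (3 equiv), KOt-Bu, THF, 0 °C; then 14, rt to 40 °C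
Reagents that add atoms: none
Why: Wittig olefination of the open hydroxy-aldehyde form of the lactol with the non-stabilised two-carbon ylide should give the masked enal (Z expected) and free the C7 hydroxyl, while the acetal oxidation level prevents conjugate addition of that hydroxyl.

Step 10
Reactants: 16 (2R,3S,4Z)-3-(Ar*CH2)-5-(1,3-dioxolan-2-yl)-2,3-dimethylpent-4-en-1-ol
Product: 17 2-[(1Z,3S,4R)-3-(Ar*CH2)-5-bromo-3,4-dimethylpent-1-en-1-yl]-1,3-dioxolane
Conditions: CBr4, PPh3, 2,6-lutidine, CH2Cl2, 0 °C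
Reagents that add atoms: tetrabromomethane, BrC(Br)(Br)Br
Why: Appel bromination of the primary alcohol at a CH2 carbon, buffered so that the acetal and the methoxymethyl ether survive.

Step 11
Reactants: 17 bromide; 18 1-bromo-2,3-dimethylbut-2-ene
Product: 20 2-[(1Z,3R,4S)-3-(Ar*CH2)-3,4,7,8-tetramethylnona-1,7-dien-1-yl]-1,3-dioxolane, via Grignard reagent 19 (not isolated)
Conditions: Mg, THF, 40 °C; then 18, Li2CuCl4 (3 mol %), THF, −40 to 0 °C
Reagents that add atoms: none
Why: Copper-catalysed coupling of the primary Grignard reagent with the allylic bromide should occur at the CH2 terminus (SN2) because the γ-carbon is fully substituted, which forms C6–C7 and brings in the tetrasubstituted ene donor.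

Step 12
Reactants: 20 diene acetal
Product: 21 (2E,4R,5S)-4-(Ar*CH2)-4,5,8,9-tetramethyldeca-2,8-dienal
Conditions: oxalic acid, THF–H2O, rt
Reagents that add atoms: water, O
Why: Mild acid hydrolysis of the allylic acetal should give the enal, which equilibrates to the E isomer under the acid, while the aryl methoxymethyl ether, the silyl ethers and the tetrasubstituted alkene tolerate the weak acid.

Step 13
Reactants: 21 (2E,4R,5S)-4-(Ar*CH2)-4,5,8,9-tetramethyldeca-2,8-dienal
Product: 23 (1R,2S,4aS,8aS)-1-(Ar*CH2)-1,2,4a-trimethyl-5-methylidenedecahydronaphthalen-7-ol (locants as in 25; the carbinol carbon is C2 of the skeleton numbering, both epimers), via aldehyde 22 (not isolated)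
Conditions: Me2AlCl (3 equiv), CH2Cl2, −78 to −20 °C; aq. KNaC4H4O6
Reagents that add atoms: none
Why: Proposed new method: Me2AlCl binds the enal of 21, the tetrasubstituted C5=C4 alkene attacks the β-carbon C10 through a chair-like six-membered transition state (6-exo closure of ring B, C5–C10 bond), and a hydrogen of a C4 methyl passes to C1 in an asynchronous type 1 ene reaction, which leaves an isopropenyl group on the new quaternary C5 and the aluminium-bound aldehyde 22. The same Lewis acid should then drive a type 2 carbonyl-ene reaction in which the isopropenyl CH2 (C3) adds to the aldehyde carbon C2 and a methyl hydrogen goes to oxygen (six-membered ring A, closed exo at the carbonyl), so that the exocyclic C4=C11 methylene is formed directly. The closest known reaction types are the Lewis-acid ene cyclisation of 1,7-dienes that carry an activated enophile, the Me2AlCl-promoted ene addition of 2,3-dimethylbut-2-ene to enals with formation of a quaternary carbon, and the sequential ene annulation of enals; new here are the tetrasubstituted ene donor in the ring-closing mode and the joining of both ene steps in one acyclic substrate. C5 and C10 are set in the first ene step, where the enal arm on C10 and the CMe2 terminus on C5 take equatorial places (trans, as in the known 1,7-diene cases) and the chair is fixed by the equatorial C8 methyl, which puts the C9 methyl axial and syn to the C5 methyl, whereas the other chair would need an axial C8 methyl and an axial arylmethyl group. The step needs attack by C5 and not C4 (six- against seven-membered ring), hydrogen transfer faster than 1,2-shifts of the zwitterion (a mild, proton-scavenging Lewis acid at low temperature), and the alkene, not the arene, as nucleophile (attack by the aryl carbon para to the silyloxy group would close a five-membered ring by an in-plane approach with poor overlap). The configuration of the new carbinol C2 is of no consequence because this oxygen is removed in steps 14 and 15.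

Step 14
Reactants: 23 decalinol
Product: 24 O-[(1R,2S,4aS,8aS)-1-(Ar*CH2)-1,2,4a-trimethyl-5-methylidenedecahydronaphthalen-7-yl] 1H-imidazole-1-carbothioate
Conditions: 1,1′-thiocarbonyldiimidazole, DMAP (cat.), ClCH2CH2Cl, 70 °C
Reagents that add atoms: 1,1′-thiocarbonyldiimidazole, S=C(n1ccnc1)n1ccnc1
Why: Thioacylation of the unhindered secondary C2 alcohol gives the thiocarbonyl derivative needed for radical deoxygenation.

Step 15
Reactants: 24 imidazolyl thiocarbonate
Product: 25 (1R,2S,4aS,8aS)-1-(Ar*CH2)-1,2,4a-trimethyl-5-methylidenedecahydronaphthalene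
Conditions: n-Bu3SnH, AIBN (cat.), toluene, 100 °C
Reagents that add atoms: none
Why: Barton–McCombie deoxygenation, in which the tin radical adds to sulfur, the C2–O bond breaks and the secondary C2 radical takes hydrogen from the tin hydride without attack on the 1,1-disubstituted alkene.

Step 16
Reactants: 25 protected decalin
Product: 26 2-{[(1R,2S,4aS,8aS)-1,2,4a-trimethyl-5-methylidenedecahydronaphthalen-1-yl]methyl}-6-(triisopropylsilyloxy)-4-[(triisopropylsilyloxy)methyl]phenol
Conditions: ZnBr2, n-PrSH, CH2Cl2, 0 °C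
Reagents that add atoms: none
Why: Lewis-acid and thiol cleavage of the aryl methoxymethyl ether (the oxocarbenium ion is trapped by the thiol) should leave the silyl ethers and the exocyclic alkene alone and free only the oxygen to be sulfated.

Step 17
Reactants: 26 phenol
Product: 27 pyridinium 2-{[(1R,2S,4aS,8aS)-1,2,4a-trimethyl-5-methylidenedecahydronaphthalen-1-yl]methyl}-6-(triisopropylsilyloxy)-4-[(triisopropylsilyloxy)methyl]phenyl sulfate
Conditions: SO3·pyridine, pyridine, 45 °C
Reagents that add atoms: sulfur trioxide–pyridine complex, O=S(=O)=O.c1ccncc1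
Why: O-Sulfation of the single free phenol with the sulfur trioxide–pyridine complex, with the regiochemistry fixed because both other oxygens are silylated.

Step 18
Reactants: 27 pyridinium aryl sulfate
Product: 28 2-hydroxy-4-(hydroxymethyl)-6-{[(1R,2S,4aS,8aS)-1,2,4a-trimethyl-5-methylidenedecahydronaphthalen-1-yl]methyl}phenyl hydrogen sulfate (target)
Conditions: n-Bu4NF, THF, 0 °C to rt; then sulfonic acid resin (H+ form), MeOH–H2O, 0 °C
Reagents that add atoms: none
Why: Fluoride cleaves the aryl and the benzylic silyl ether while the aryl sulfate monoester anion is inert to fluoride and base, and brief contact with the cold acid resin exchanges the cations for protons.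

**Compound list**
1 | 3,4-dihydroxybenzaldehyde | O=Cc1ccc(O)c(O)c1 | starting material
2 | 3-hydroxy-4-(methoxymethoxy)benzaldehyde | O=Cc1ccc(OCOC)c(O)c1 | intermediate
3 | 5-(hydroxymethyl)-2-(methoxymethoxy)phenol | OCc1ccc(OCOC)c(O)c1 | intermediate
4 | triisopropyl{[4-(methoxymethoxy)-3-(triisopropylsilyloxy)phenyl]methoxy}silane | COCOc1ccc(CO[Si](C(C)C)(C(C)C)C(C)C)cc1O[Si](C(C)C)(C(C)C)C(C)C | intermediate
5 | Ar*Li, {2-(methoxymethoxy)-3-(triisopropylsilyloxy)-5-[(triisopropylsilyloxy)methyl]phenyl}lithium | [Li]c1cc(CO[Si](C(C)C)(C(C)C)C(C)C)cc(O[Si](C(C)C)(C(C)C)C(C)C)c1OCOC | intermediate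
6 | Ar*CHO, 2-(methoxymethoxy)-3-(triisopropylsilyloxy)-5-[(triisopropylsilyloxy)methyl]benzaldehyde | O=Cc1cc(CO[Si](C(C)C)(C(C)C)C(C)C)cc(O[Si](C(C)C)(C(C)C)C(C)C)c1OCOC | intermediate
7 | Ar*CH2OH, {2-(methoxymethoxy)-3-(triisopropylsilyloxy)-5-[(triisopropylsilyloxy)methyl]phenyl}methanol | OCc1cc(CO[Si](C(C)C)(C(C)C)C(C)C)cc(O[Si](C(C)C)(C(C)C)C(C)C)c1OCOC | intermediate
8 | Ar*CH2Br, 1-(bromomethyl)-2-(methoxymethoxy)-3-(triisopropylsilyloxy)-5-[(triisopropylsilyloxy)methyl]benzene | BrCc1cc(CO[Si](C(C)C)(C(C)C)C(C)C)cc(O[Si](C(C)C)(C(C)C)C(C)C)c1OCOC | intermediate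
9 | (R)-4-methyloxolan-2-one | O=C1C[C@@H](C)CO1 | starting material
10 | lithium enolate of 9 | [Li]OC1=C[C@@H](C)CO1 | intermediate
11 | (3R,4R)-3,4-dimethyloxolan-2-one (trans) | O=C1[C@H](C)[C@@H](C)CO1 | intermediate
12 | lithium enolate of 11 | [Li]OC1=C(C)[C@@H](C)CO1 | intermediate
13 | (3R,4R)-3-(Ar*CH2)-3,4-dimethyloxolan-2-one | O=C1[C@](C)(Cc3cc(CO[Si](C(C)C)(C(C)C)C(C)C)cc(O[Si](C(C)C)(C(C)C)C(C)C)c3OCOC)[C@@H](C)CO1 | intermediate
14 | (3R,4R)-3-(Ar*CH2)-3,4-dimethyloxolan-2-ol (both C2 epimers) | OC1[C@](C)(Cc3cc(CO[Si](C(C)C)(C(C)C)C(C)C)cc(O[Si](C(C)C)(C(C)C)C(C)C)c3OCOC)[C@@H](C)CO1 | intermediate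
15 | (1,3-dioxolan-2-ylmethyl)triphenylphosphonium bromide | [Br-].C(C1OCCO1)[P+](c1ccccc1)(c1ccccc1)c1ccccc1 | starting material
16 | (2R,3S,4Z)-3-(Ar*CH2)-5-(1,3-dioxolan-2-yl)-2,3-dimethylpent-4-en-1-ol | C(/C4OCCO4)=C/[C@](C)(Cc3cc(CO[Si](C(C)C)(C(C)C)C(C)C)cc(O[Si](C(C)C)(C(C)C)C(C)C)c3OCOC)[C@@H](C)CO | intermediate
17 | 2-[(1Z,3S,4R)-3-(Ar*CH2)-5-bromo-3,4-dimethylpent-1-en-1-yl]-1,3-dioxolane | C(/C4OCCO4)=C/[C@](C)(Cc3cc(CO[Si](C(C)C)(C(C)C)C(C)C)cc(O[Si](C(C)C)(C(C)C)C(C)C)c3OCOC)[C@@H](C)CBr | intermediate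
18 | 1-bromo-2,3-dimethylbut-2-ene | BrCC(C)=C(C)C | starting material
19 | [(2R,3S,4Z)-3-(Ar*CH2)-5-(1,3-dioxolan-2-yl)-2,3-dimethylpent-4-en-1-yl]magnesium bromide | C(/C4OCCO4)=C/[C@](C)(Cc3cc(CO[Si](C(C)C)(C(C)C)C(C)C)cc(O[Si](C(C)C)(C(C)C)C(C)C)c3OCOC)[C@@H](C)C[Mg]Br | intermediate
20 | 2-[(1Z,3R,4S)-3-(Ar*CH2)-3,4,7,8-tetramethylnona-1,7-dien-1-yl]-1,3-dioxolane | C(/C4OCCO4)=C/[C@](C)(Cc3cc(CO[Si](C(C)C)(C(C)C)C(C)C)cc(O[Si](C(C)C)(C(C)C)C(C)C)c3OCOC)[C@@H](C)CCC(C)=C(C)C | intermediate
21 | (2E,4R,5S)-4-(Ar*CH2)-4,5,8,9-tetramethyldeca-2,8-dienal | O=C/C=C/[C@](C)(Cc3cc(CO[Si](C(C)C)(C(C)C)C(C)C)cc(O[Si](C(C)C)(C(C)C)C(C)C)c3OCOC)[C@@H](C)CCC(C)=C(C)C | intermediate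
22 | 2-[(1S,2R,3S,6S)-2-(Ar*CH2)-2,3,6-trimethyl-6-(prop-1-en-2-yl)cyclohexyl]acetaldehyde | O=CC[C@H]1[C@](C)(Cc3cc(CO[Si](C(C)C)(C(C)C)C(C)C)cc(O[Si](C(C)C)(C(C)C)C(C)C)c3OCOC)[C@@H](C)CC[C@@]1(C(C)=C)C | intermediate
23 | (1R,2S,4aS,8aS)-1-(Ar*CH2)-1,2,4a-trimethyl-5-methylidenedecahydronaphthalen-7-ol (locants as in 25; both carbinol epimers) | C=C1CC(O)C[C@H]2[C@](C)(Cc3cc(CO[Si](C(C)C)(C(C)C)C(C)C)cc(O[Si](C(C)C)(C(C)C)C(C)C)c3OCOC)[C@@H](C)CC[C@]12C | intermediate
24 | O-[(1R,2S,4aS,8aS)-1-(Ar*CH2)-1,2,4a-trimethyl-5-methylidenedecahydronaphthalen-7-yl] 1H-imidazole-1-carbothioate | C=C1CC(OC(=S)n4ccnc4)C[C@H]2[C@](C)(Cc3cc(CO[Si](C(C)C)(C(C)C)C(C)C)cc(O[Si](C(C)C)(C(C)C)C(C)C)c3OCOC)[C@@H](C)CC[C@]12C | intermediate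
25 | (1R,2S,4aS,8aS)-1-(Ar*CH2)-1,2,4a-trimethyl-5-methylidenedecahydronaphthalene | C=C1CCC[C@H]2[C@](C)(Cc3cc(CO[Si](C(C)C)(C(C)C)C(C)C)cc(O[Si](C(C)C)(C(C)C)C(C)C)c3OCOC)[C@@H](C)CC[C@]12C | intermediate
26 | 2-{[(1R,2S,4aS,8aS)-1,2,4a-trimethyl-5-methylidenedecahydronaphthalen-1-yl]methyl}-6-(triisopropylsilyloxy)-4-[(triisopropylsilyloxy)methyl]phenol | C=C1CCC[C@H]2[C@](C)(Cc3cc(CO[Si](C(C)C)(C(C)C)C(C)C)cc(O[Si](C(C)C)(C(C)C)C(C)C)c3O)[C@@H](C)CC[C@]12C | intermediate
27 | pyridinium salt of the aryl sulfate of 26 | C=C1CCC[C@H]2[C@](C)(Cc3cc(CO[Si](C(C)C)(C(C)C)C(C)C)cc(O[Si](C(C)C)(C(C)C)C(C)C)c3OS(=O)(=O)[O-])[C@@H](C)CC[C@]12C.c1cc[nH+]cc1 | intermediate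
28 | 2-hydroxy-4-(hydroxymethyl)-6-{[(1R,2S,4aS,8aS)-1,2,4a-trimethyl-5-methylidenedecahydronaphthalen-1-yl]methyl}phenyl hydrogen sulfate | C=C1CCC[C@H]2[C@](C)(Cc3cc(CO)cc(O)c3OS(=O)(=O)O)[C@@H](C)CC[C@]12C | target

**Summary**
Total steps: 18. Longest linear sequence: 17 steps (steps 1–5 and 7–18).

Steps most likely to fail:

Step 13 (proposed new method). The zwitterion formed after C5–C10 bond formation may be diverted into 1,2-shifts, cyclobutane closure or chloride capture, the arene may attack in place of the alkene, or the ring fusion may form cis. Fallback with known chemistry (Michael addition, then aldol condensation): it sets out from bromide 17 by way of its Grignard reagent 19, formed as in step 11. Conjugate addition of 19 to 3-methylbut-3-en-2-one (CuBr·SMe2 cat., THF, −78 °C) would give the methyl ketone with the masked enal, F1. Oxalic acid in THF–H2O would give the keto enal F2. KOt-Bu in t-BuOH would then close ring B by 6-exo Michael addition of the C5 enolate to C10 and ring A by aldol condensation of C3 with the C2 aldehyde, giving the trans-fused bicyclic enone F3. Hydrogenation (H2, Pd/C, EtOAc) would give the saturated C4 ketone F4, and Wittig methylenation (Ph3P=CH2, toluene, 90 °C) would give 25, where the route is rejoined; steps 14 and 15 then fall away.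

Step 11. The coupling may go through attack at the γ-carbon of the allylic bromide to give the branched isomer, through homocoupling, or the Grignard reagent may form sluggishly. Fallback (B-alkyl Suzuki–Miyaura coupling): from alcohol 16, Dess–Martin periodinane (NaHCO3, CH2Cl2) would give the aldehyde F5, and Ph3P=CH2 (THF, −78 to 0 °C) the terminal alkene F6. Hydroboration with 9-BBN-H (THF, rt), selective for the monosubstituted alkene, would give the primary alkylborane F7. Without isolation, F7 would be coupled with 2-bromo-3-methylbut-2-ene (Pd(dppf)Cl2, K3PO4, DMF–H2O, 50 °C) to give 20.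

Step 17. Sulfation of the doubly flanked phenol may be slow, which would allow migration of the neighbouring silyl group to the free oxygen or loss of the sulfate on work-up. Fallback (protected sulfate diester): from phenol 26, 2,2,2-trichloroethyl chlorosulfate (Et3N, DMAP, THF, 0 °C) would give the aryl 2,2,2-trichloroethyl sulfate F8. HF·pyridine (THF, 0 °C) would remove both silyl groups to give the diol F9. Zn dust and HCO2NH4 in MeOH would cleave the trichloroethyl group by reductive fragmentation, and the cation exchange of step 18 would give 28.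

**Further compounds**
F1 | step 13 | methyl ketone with masked enal, 7-(Ar*CH2)-9-(1,3-dioxolan-2-yl)-3,6,7-trimethylnon-8-en-2-one (Z alkene, C8 and C9 of the skeleton as in 20, both epimers at the carbon next to the ketone) | C(/C4OCCO4)=C/[C@](C)(Cc3cc(CO[Si](C(C)C)(C(C)C)C(C)C)cc(O[Si](C(C)C)(C(C)C)C(C)C)c3OCOC)[C@@H](C)CCC(C)C(C)=O
F2 | step 13 | keto enal, (2E)-4-(Ar*CH2)-4,5,8-trimethyl-9-oxodec-2-enal (C4 and C5 of the chain as in 21) | O=C/C=C/[C@](C)(Cc3cc(CO[Si](C(C)C)(C(C)C)C(C)C)cc(O[Si](C(C)C)(C(C)C)C(C)C)c3OCOC)[C@@H](C)CCC(C)C(C)=O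
F3 | step 13 | trans-fused bicyclic enone, skeleton of 25 with C4=O in place of C4=CH2 and a C2=C3 double bond | O=C1C=CC[C@H]2[C@](C)(Cc3cc(CO[Si](C(C)C)(C(C)C)C(C)C)cc(O[Si](C(C)C)(C(C)C)C(C)C)c3OCOC)[C@@H](C)CC[C@]12C
F4 | step 13 | saturated C4 ketone, skeleton of 25 with C4=O in place of C4=CH2 | O=C1CCC[C@H]2[C@](C)(Cc3cc(CO[Si](C(C)C)(C(C)C)C(C)C)cc(O[Si](C(C)C)(C(C)C)C(C)C)c3OCOC)[C@@H](C)CC[C@]12C
F5 | step 11 | aldehyde from 16, 3-(Ar*CH2)-5-(1,3-dioxolan-2-yl)-2,3-dimethylpent-4-enal (Z, stereocentres as in 16) | C(/C4OCCO4)=C/[C@](C)(Cc3cc(CO[Si](C(C)C)(C(C)C)C(C)C)cc(O[Si](C(C)C)(C(C)C)C(C)C)c3OCOC)[C@@H](C)C=O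
F6 | step 11 | terminal alkene, 2-[3-(Ar*CH2)-3,4-dimethylhexa-1,5-dien-1-yl]-1,3-dioxolane (1Z, stereocentres as in 16) | C(/C4OCCO4)=C/[C@](C)(Cc3cc(CO[Si](C(C)C)(C(C)C)C(C)C)cc(O[Si](C(C)C)(C(C)C)C(C)C)c3OCOC)[C@@H](C)C=C
F7 | step 11 | primary alkylborane, the 9-borabicyclo[3.3.1]nonan-9-yl adduct at the terminal carbon of F6 | C(/C4OCCO4)=C/[C@](C)(Cc3cc(CO[Si](C(C)C)(C(C)C)C(C)C)cc(O[Si](C(C)C)(C(C)C)C(C)C)c3OCOC)[C@@H](C)CCB5C6CCCC5CCC6
F8 | step 17 | aryl 2,2,2-trichloroethyl sulfate of 26 | C=C1CCC[C@H]2[C@](C)(Cc3cc(CO[Si](C(C)C)(C(C)C)C(C)C)cc(O[Si](C(C)C)(C(C)C)C(C)C)c3OS(=O)(=O)OCC(Cl)(Cl)Cl)[C@@H](C)CC[C@]12C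
F9 | step 17 | desilylated aryl 2,2,2-trichloroethyl sulfate (2,2,2-trichloroethyl ester of 28) | C=C1CCC[C@H]2[C@](C)(Cc3cc(CO)cc(O)c3OS(=O)(=O)OCC(Cl)(Cl)Cl)[C@@H](C)CC[C@]12C
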